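Birch at 8.00 min has the right-handed substrate ahead of the left-handed by 2.8 percentage points, out of a total loss of 6.60%.

| flask | left-handed substrate | right-handed substrate | partner | remark | time |
|---|---|---|---|---|---|
| ash | 0.11 M | 0.11 M | 2.2 equiv | run made earlier |  |
| birch | 0.17 M | 0.17 M | 2.2 equiv | run made earlier |  |
| maple | 0.22 M | 0.22 M | 1.1 equiv | run made earlier |  |
| flask | 0.22 M | 0.22 M | 2.20 equiv |  | 1.5 h |

| run | time / min | left-handed substrate / % | right-handed substrate / % |
|---|---|---|---|
| ash | 10.0 | 46.3 | 48.1 |
| ash | 25.0 | 43.1 | 44.8 |
| ash | 50.0 | 40.2 | 42.2 |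
| ash | 80.0 | 38.9 | 40.3 |
| ash | 120 | 37.5 | 38.9 |
| birch | 8.00 | 45.3 | 48.1 |
| birch | 15.0 | 42.7 | 46.3 |
| birch | 30.0 | 39.8 | 43.7 |
| birch | 60.0 | 38.0 | 39.5 |
| birch | 120 | 36.3 | 36.1 |
| maple | 20.0 | 43.6 | 46.4 |
| maple | 40.0 | 41.7 | 44.4 |
| maple | 60.0 | 41.2 | 43.1 |
| maple | 80.0 | 39.3 | 41.4 |
| maple | 120 | 39.0 | 40.1 |

(scatter of a reading: 0.5 percentage points)

- partner is single-handed; left-handed substrate and right-handed substrate are mirror images of each other, charged as a racemate, each of them at the stated concentration
- an excess is the difference of the two amounts in percent of their sum
- what has gone into achiral form counts as reacted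
- an excess is below zero if the other one leads
- the handed part of partner does not stay in what it makes, so the products of the two hands are mirror images too

* part of the left-handed substrate and right-handed substrate charged together that has reacted at 1.5 h
* excess of left-handed product over right-handed product in the product at 1.5 h
* excess of right-handed substrate over left-handed substrate among what is left of the two at 1.5 h

The next run is the flask as listed, and my choice is whether to raise partner to improve the excess in the product. In birch the gap at 30.0 min is 3.9 points, far smaller than the 39.8% of left-handed substrate then present, and at 120 min it reads −0.2 points. So I freeze the two substrates as equal, and the products then form in a constant ratio. But the gap falls while the loss grows, so I take it that substrate crosses between the hands through the achiral form, and late gaps say nothing of the products; I read the earliest one.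

The gap's share of the loss is g = 42.4%. From it, s = (one plus g)/(one minus g) = 2.47: this is my estimate of the selectivity factor, left-handed product formed per right-handed product. The formula counts the whole loss as product and ignores any crossing, and both lean it low. It rests on two readings, each good to 0.5 points, so it is rough. While the substrates stay level, s doesn't depend on the partner charge, so I leave partner at 2.20 equiv and commit to eP near 42.4%.

The forecast gives c = 28%, eP = 35% and eS = 1.3%, saying “Early selectivity suggests about 35%, possibly higher”. On eP I stand above it.

The flask gives c = 27.9%, eP = 43.6% and eS = 1.83%.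

    partner + left-handed substrate → left-handed product (k = 6.80 × 10⁻⁴ M⁻¹ s⁻¹)
    partner + right-handed substrate → right-handed product (k = 2.50 × 10⁻⁴ M⁻¹ s⁻¹)
    left-handed substrate ⇌ achiral form (K = 0.0140, k = 7.20 × 10⁻⁴ s⁻¹)
    right-handed substrate ⇌ achiral form (K = 0.0140, k = 7.20 × 10⁻⁴ s⁻¹)
    partner → decomposed reagent (k = 1.00 × 10⁻⁴ s⁻¹)
    partner → decomposition product (k = 2.10 × 10⁻⁶ s⁻¹)
    2 partner → self-condensation product (k = 8.60 × 10⁻⁴ M⁻¹ s⁻¹)

The flask's product ratio at 1.50 h is 2.55, against my reading s = 2.47. A neighbouring flask changes one setting, partner at 8.80 equiv, and reaches c = 46.8%, with 0.372% in achiral form. Dividing the 46.4% of product by one plus s gives 13.4% right-handed product; that neighbour holds 13.8%, at eP = 40.4%.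

The data come from a simulation from invented constants; noise was put on by code.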